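**Retrosynthetic overview**

- The strategy rests on ring C: C2–C3–C4 is a 3-oxy-2-arylpropanoyl unit (C2 on O1, ring B on C3, C4 the ketone), and ring A is a phloroglucinol whose two carbons ortho to O1 are equivalent. The last skeletal bond, C4–C4a, is therefore cut as an intramolecular Friedel–Crafts acylation of an (R)-2-aryl-3-aryloxypropanoic acid.
- The acid is cut at C2–C3 into a chromenylacetyl (S)-4-benzyloxazolidinone, whose Cl3Ti enolate sets C3, and a 3,5-bis(silyloxy)phenoxymethyl chloride made from phloroglucinol.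
- The chromenylacetic acid comes from 2,4-dihydroxybenzaldehyde by chromenylation with 3-methylbut-2-enal, silylation and one-carbon homologation (Wittig, hydrolysis, Pinnick).
- Ring order: the pyran ring of the chromene first (on ring B), ring C last; rings A and B are bought as arenes; the three TIPS ethers are removed at the end with HF·pyridine.

Key step: step 12

Remark on the chemistry: C3 of the target is read as (R) (priority C4 > C2 > aryl > H); the same spatial arrangement is also (R) in the open-chain acid and in the acyl imide.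

**Route**

Step 1
Reactants: 1 2,4-dihydroxybenzaldehyde; 2 3-methylbut-2-enal
Product: 4 5-hydroxy-2,2-dimethyl-2H-chromene-6-carbaldehyde, via ortho-quinone methide 3 (not isolated)
Conditions: pyridine, 120 °C (sealed tube)
Reagents that add atoms: none
Why: Pyridine-mediated chromenylation (aldol-type condensation at C3 of the resorcinol ring, loss of water to the ortho-quinone methide, oxa-6π electrocyclisation) should close the pyran through the free 4-OH, because the 2-OH is held in a hydrogen bond to the formyl group, giving the angular 5-hydroxy-6-formyl isomer.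

Step 2
Reactants: 4 5-hydroxy-2,2-dimethyl-2H-chromene-6-carbaldehyde
Product: 5 2,2-dimethyl-5-(triisopropylsilyloxy)-2H-chromene-6-carbaldehyde
Conditions: iPr3SiOTf, 2,6-lutidine, CH2Cl2, 0 °C → rt
Reagents that add atoms: triisopropylsilyl trifluoromethanesulfonate, CC(C)[Si](OS(=O)(=O)C(F)(F)F)(C(C)C)C(C)C
Why: Silyl ether formation on a hydrogen-bonded, doubly ortho-substituted phenol needs the silyl triflate, and the bulky TIPS group is chosen because it must survive hydroperoxide and Lewis acids later and must make this oxygen a poor acyl acceptor in step 12.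

Step 3
Reactants: 5 2,2-dimethyl-5-(triisopropylsilyloxy)-2H-chromene-6-carbaldehyde
Product: 6 6-(2-methoxyvinyl)-2,2-dimethyl-5-(triisopropylsilyloxy)-2H-chromene (E/Z mixture)
Conditions: Ph3P(CH2OMe)Cl, KN(SiMe3)2, THF, 0 °C → rt
Reagents that add atoms: (methoxymethyl)triphenylphosphonium chloride, COC[P+](c1ccccc1)(c1ccccc1)c1ccccc1.[Cl-]
Why: Wittig olefination with methoxymethylenetriphenylphosphorane adds the extra carbon as an enol ether, and both alkene isomers serve equally in the next step.

Step 4
Reactants: 6 6-(2-methoxyvinyl)-2,2-dimethyl-5-(triisopropylsilyloxy)-2H-chromene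
Product: 7 2-[2,2-dimethyl-5-(triisopropylsilyloxy)-2H-chromen-6-yl]acetaldehyde
Conditions: 1 M HCl (aq), THF, rt; product used crude
Reagents that add atoms: water, O
Why: Acid-catalysed enol ether hydrolysis (C-protonation, hemiacetal, loss of methanol) should unmask the arylacetaldehyde under conditions that aryl TIPS ethers and the 2,2-dimethylchromene tolerate.

Step 5
Reactants: 7 2-[2,2-dimethyl-5-(triisopropylsilyloxy)-2H-chromen-6-yl]acetaldehyde
Product: 8 2-[2,2-dimethyl-5-(triisopropylsilyloxy)-2H-chromen-6-yl]acetic acid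
Conditions: NaClO2, NaH2PO4, 2-methyl-2-butene, t-BuOH/H2O, 0 °C → rt
Reagents that add atoms: sodium chlorite, [Na+].[O-]Cl=O
Why: Pinnick oxidation takes the aldehyde to the acid under buffered conditions, with 2-methyl-2-butene taking up HOCl so that the chromene double bond is not chlorinated.

Step 6
Reactants: 8 2-[2,2-dimethyl-5-(triisopropylsilyloxy)-2H-chromen-6-yl]acetic acid; 9 (S)-4-benzyl-2-oxazolidinone
Product: 11 (4S)-4-benzyl-3-{2-[2,2-dimethyl-5-(triisopropylsilyloxy)-2H-chromen-6-yl]acetyl}oxazolidin-2-one, via mixed pivalic anhydride 10 (not isolated)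
Conditions: t-BuCOCl, Et3N, THF, −20 °C; then LiCl, 9, −20 °C → rt
Reagents that add atoms: none
Why: Mixed-anhydride N-acylation of the oxazolidinone under LiCl/Et3N activation should occur at the less hindered arylacetyl carbonyl, and no stereocentre is involved.

Step 7
Reactants: 12 phloroglucinol
Product: 13 3,5-bis(triisopropylsilyloxy)phenol
Conditions: iPr3SiCl (2.0 equiv), imidazole, DMF, 0 °C → rt; chromatography
Reagents that add atoms: chlorotriisopropylsilane, CC(C)[Si](Cl)(C(C)C)C(C)C
Why: Statistical silylation of three equivalent phenols with two equivalents of silyl chloride should give the bis-ether as the main component, separable from the mono- and tris-ethers, which can be recycled.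

Step 8
Reactants: 13 3,5-bis(triisopropylsilyloxy)phenol
Product: 14 [3,5-bis(triisopropylsilyloxy)phenoxy]methyl methyl sulfide
Conditions: NaH, ClCH2SMe, NaI (cat.), DMF, 0 °C → rt
Reagents that add atoms: chloromethyl methyl sulfide, CSCCl
Why: Williamson etherification of the phenoxide with the iodide-activated chloromethyl sulfide installs the (methylthio)methyl ether, and the bulky TIPS groups should resist silyl transfer at this temperature.

Step 9
Reactants: 14 [3,5-bis(triisopropylsilyloxy)phenoxy]methyl methyl sulfide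
Product: 15 1-(chloromethoxy)-3,5-bis(triisopropylsilyloxy)benzene
Conditions: SO2Cl2 (1.0 equiv), CH2Cl2, −78 °C; then cyclohexene, −78 → 0 °C; evaporate, use crude at once
Reagents that add atoms: sulfuryl chloride, O=S(=O)(Cl)Cl
Why: S-chlorination and Pummerer-type fragmentation of the O,S-acetal replace SMe by Cl (the standard route to α-chloro ethers), while the low temperature and the cyclohexene trap for MeSCl protect the electron-rich ring from chlorination and sulfenylation.

Step 10
Reactants: 11 (4S)-4-benzyl-3-{2-[2,2-dimethyl-5-(triisopropylsilyloxy)-2H-chromen-6-yl]acetyl}oxazolidin-2-one; 15 1-(chloromethoxy)-3,5-bis(triisopropylsilyloxy)benzene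
Product: 17 (4S)-4-benzyl-3-{(2R)-3-[3,5-bis(triisopropylsilyloxy)phenoxy]-2-[2,2-dimethyl-5-(triisopropylsilyloxy)-2H-chromen-6-yl]propanoyl}oxazolidin-2-one, via Cl3Ti Z-enolate 16 (not isolated)
Conditions: TiCl4 (1.0 equiv), iPr2NEt, CH2Cl2, 0 °C; then 15, 0 °C
Reagents that add atoms: none
Why: Evans alkylation of a chelated Cl3Ti Z-enolate with an α-chloro ether (the reaction type of the benzyloxymethyl chloride alkylation) should set C3 as (R), because the benzyl group of the (S)-auxiliary blocks one enolate face and the CH2OAr group enters from the other.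

Step 11
Reactants: 17 (4S)-4-benzyl-3-{(2R)-3-[3,5-bis(triisopropylsilyloxy)phenoxy]-2-[2,2-dimethyl-5-(triisopropylsilyloxy)-2H-chromen-6-yl]propanoyl}oxazolidin-2-one
Product: 19 (2R)-3-[3,5-bis(triisopropylsilyloxy)phenoxy]-2-[2,2-dimethyl-5-(triisopropylsilyloxy)-2H-chromen-6-yl]propanoic acid, via peroxy acid 18 (not isolated)
Conditions: LiOH, H2O2, THF/H2O, 0 °C; then Na2SO3 (aq); then 1 M HCl to pH 3
Reagents that add atoms: hydrogen peroxide, OO
Why: Evans hydroperoxide cleavage attacks the exocyclic acyl carbonyl selectively, sulfite reduces the peroxy acid before acidification, and at 0 °C the carboxylate formed should not be deprotonated further, so the α-aryl stereocentre and the aryl silyl ethers should survive.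

Step 12
Reactants: 19 (2R)-3-[3,5-bis(triisopropylsilyloxy)phenoxy]-2-[2,2-dimethyl-5-(triisopropylsilyloxy)-2H-chromen-6-yl]propanoic acid
Product: 21 (3R)-5,7-bis(triisopropylsilyloxy)-3-[2,2-dimethyl-5-(triisopropylsilyloxy)-2H-chromen-6-yl]chroman-4-one, via acyl chloride 20 (not isolated)
Conditions: Me2C=C(Cl)NMe2, CH2Cl2, 0 °C → rt; then SnCl4 (2.2 equiv, one equivalent is bound by the amide by-product), CH2Cl2, −78 °C; cold NaHCO3 (aq) quench
Reagents that add atoms: none
Why: The chloroenamine converts acid 19 into acyl chloride 20 without base or free HCl, and SnCl4 then polarises the C–Cl bond so that the acyl carbon (C4) is attacked by a ring-A carbon ortho to O1, giving a Wheland intermediate that loses HCl and forms the C4–C4a bond. The closest known reaction type is the intramolecular Friedel–Crafts acylation of 3-aryloxypropanoic acids to chroman-4-ones. Ring C closes in a 6-exo-trig mode at the acyl carbon, with the arene π bond inside the new ring. No new stereocentre is formed, and C3 is carried over from step 10, where the auxiliary fixed it. The step needs site selectivity (the two carbons ortho to O1 are equivalent through the 3,5-disilyloxy pattern and the para carbon cannot reach C4), C-acylation in preference to acyl transfer onto the 2′-oxygen of ring B or loss of CO from a free acylium ion, and retention at C3. These should be secured by the high nucleophilicity of the trioxygenated ring, which lets the SnCl4-bound acyl chloride react at −78 °C before ketene or enol formation, by the bulk of the TIPS group on the 2′-oxygen, and by the absence of any base.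

Step 13
Reactants: 21 (3R)-5,7-bis(triisopropylsilyloxy)-3-[2,2-dimethyl-5-(triisopropylsilyloxy)-2H-chromen-6-yl]chroman-4-one
Product: 22 (3R)-5,7-dihydroxy-3-(5-hydroxy-2,2-dimethyl-2H-chromen-6-yl)chroman-4-one
Conditions: HF·pyridine, pyridine, THF, 0 °C → rt
Reagents that add atoms: none
Why: Fluoride desilylation under buffered, weakly acidic conditions should free the three phenols without creating a basic phenoxide or enolate medium, so C3 should not epimerise and the chromene stays untouched.

**Compound list**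

1 | 2,4-dihydroxybenzaldehyde | O=Cc1ccc(O)cc1O | starting material
2 | 3-methylbut-2-enal | CC(C)=CC=O | starting material
3 | 2-hydroxy-3-(3-methylbut-2-en-1-ylidene)-4-oxocyclohexa-1,5-diene-1-carbaldehyde (ortho-quinone methide, formed in the flask, not isolated) | O=CC1=C(O)C(=CC=C(C)C)C(=O)C=C1 | intermediate
4 | 5-hydroxy-2,2-dimethyl-2H-chromene-6-carbaldehyde | CC1(C)C=Cc2c(ccc(C=O)c2O)O1 | intermediate
5 | 2,2-dimethyl-5-(triisopropylsilyloxy)-2H-chromene-6-carbaldehyde | CC1(C)C=Cc2c(ccc(C=O)c2O[Si](C(C)C)(C(C)C)C(C)C)O1 | intermediate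
6 | 6-(2-methoxyvinyl)-2,2-dimethyl-5-(triisopropylsilyloxy)-2H-chromene (E/Z mixture) | CC1(C)C=Cc2c(ccc(C=COC)c2O[Si](C(C)C)(C(C)C)C(C)C)O1 | intermediate
7 | 2-[2,2-dimethyl-5-(triisopropylsilyloxy)-2H-chromen-6-yl]acetaldehyde | CC1(C)C=Cc2c(ccc(CC=O)c2O[Si](C(C)C)(C(C)C)C(C)C)O1 | intermediate
8 | 2-[2,2-dimethyl-5-(triisopropylsilyloxy)-2H-chromen-6-yl]acetic acid | CC1(C)C=Cc2c(ccc(CC(=O)O)c2O[Si](C(C)C)(C(C)C)C(C)C)O1 | intermediate
9 | (S)-4-benzyl-2-oxazolidinone | O=C1N[C@@H](Cc2ccccc2)CO1 | starting material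
10 | mixed anhydride of acid 8 with pivalic acid (formed in the flask, not isolated) | CC1(C)C=Cc2c(ccc(CC(=O)OC(=O)C(C)(C)C)c2O[Si](C(C)C)(C(C)C)C(C)C)O1 | intermediate
11 | (4S)-4-benzyl-3-{2-[2,2-dimethyl-5-(triisopropylsilyloxy)-2H-chromen-6-yl]acetyl}oxazolidin-2-one | CC1(C)C=Cc2c(ccc(CC(=O)N3[C@@H](Cc4ccccc4)COC3=O)c2O[Si](C(C)C)(C(C)C)C(C)C)O1 | intermediate
12 | phloroglucinol | Oc1cc(O)cc(O)c1 | starting material
13 | 3,5-bis(triisopropylsilyloxy)phenol | Oc1cc(O[Si](C(C)C)(C(C)C)C(C)C)cc(O[Si](C(C)C)(C(C)C)C(C)C)c1 | intermediate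
14 | [3,5-bis(triisopropylsilyloxy)phenoxy]methyl methyl sulfide | CSCOc1cc(O[Si](C(C)C)(C(C)C)C(C)C)cc(O[Si](C(C)C)(C(C)C)C(C)C)c1 | intermediate
15 | 1-(chloromethoxy)-3,5-bis(triisopropylsilyloxy)benzene | ClCOc1cc(O[Si](C(C)C)(C(C)C)C(C)C)cc(O[Si](C(C)C)(C(C)C)C(C)C)c1 | intermediate
16 | Cl3Ti Z-enolate of imide 11 (formed in the flask, not isolated) | CC1(C)C=Cc2c(ccc(/C=C(\O[Ti](Cl)(Cl)Cl)N3[C@@H](Cc4ccccc4)COC3=O)c2O[Si](C(C)C)(C(C)C)C(C)C)O1 | intermediate
17 | (4S)-4-benzyl-3-{(2R)-3-[3,5-bis(triisopropylsilyloxy)phenoxy]-2-[2,2-dimethyl-5-(triisopropylsilyloxy)-2H-chromen-6-yl]propanoyl}oxazolidin-2-one | CC1(C)C=Cc2c(ccc([C@@H](C(=O)N3[C@@H](Cc4ccccc4)COC3=O)COc5cc(O[Si](C(C)C)(C(C)C)C(C)C)cc(O[Si](C(C)C)(C(C)C)C(C)C)c5)c2O[Si](C(C)C)(C(C)C)C(C)C)O1 | intermediate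
18 | (2R)-3-[3,5-bis(triisopropylsilyloxy)phenoxy]-2-[2,2-dimethyl-5-(triisopropylsilyloxy)-2H-chromen-6-yl]propaneperoxoic acid (formed in the flask, not isolated) | CC1(C)C=Cc2c(ccc([C@@H](C(=O)OO)COc3cc(O[Si](C(C)C)(C(C)C)C(C)C)cc(O[Si](C(C)C)(C(C)C)C(C)C)c3)c2O[Si](C(C)C)(C(C)C)C(C)C)O1 | intermediate
19 | (2R)-3-[3,5-bis(triisopropylsilyloxy)phenoxy]-2-[2,2-dimethyl-5-(triisopropylsilyloxy)-2H-chromen-6-yl]propanoic acid | CC1(C)C=Cc2c(ccc([C@@H](C(=O)O)COc3cc(O[Si](C(C)C)(C(C)C)C(C)C)cc(O[Si](C(C)C)(C(C)C)C(C)C)c3)c2O[Si](C(C)C)(C(C)C)C(C)C)O1 | intermediate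
20 | (2R)-3-[3,5-bis(triisopropylsilyloxy)phenoxy]-2-[2,2-dimethyl-5-(triisopropylsilyloxy)-2H-chromen-6-yl]propanoyl chloride (formed in the flask, not isolated) | CC1(C)C=Cc2c(ccc([C@@H](C(=O)Cl)COc3cc(O[Si](C(C)C)(C(C)C)C(C)C)cc(O[Si](C(C)C)(C(C)C)C(C)C)c3)c2O[Si](C(C)C)(C(C)C)C(C)C)O1 | intermediate
21 | (3R)-5,7-bis(triisopropylsilyloxy)-3-[2,2-dimethyl-5-(triisopropylsilyloxy)-2H-chromen-6-yl]chroman-4-one | CC1(C)C=Cc2c(ccc([C@@H]3COc4cc(O[Si](C(C)C)(C(C)C)C(C)C)cc(O[Si](C(C)C)(C(C)C)C(C)C)c4C3=O)c2O[Si](C(C)C)(C(C)C)C(C)C)O1 | intermediate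
22 | (3R)-5,7-dihydroxy-3-(5-hydroxy-2,2-dimethyl-2H-chromen-6-yl)chroman-4-one | CC1(C)C=Cc2c(ccc([C@@H]3COc4cc(O)cc(O)c4C3=O)c2O)O1 | target

**Step count and risks**

Total step count: 13. Longest linear sequence: 10 steps (steps 1–6 and 10–13, from 2,4-dihydroxybenzaldehyde); the ring-A fragment takes 3 steps (7–9).

Steps most likely to fail, in order of risk:

1. Step 12. The C3 configuration may erode through enolisation or ketene formation of the SnCl4-activated acyl chloride. Ring closure may also lose out to loss of CO from a free acylium ion, or to acyl transfer onto the 2′-oxygen with loss of its silyl group. Partial loss of the 5-O-silyl group after closure would be harmless, since step 13 removes it anyway. The fallback sets out from 21 of lowered enantiomeric purity and comes back at 21. The ketone is reduced by asymmetric transfer hydrogenation with dynamic kinetic resolution (RuCl[(R,R)-TsDPEN](p-cymene), HCO2H/Et3N, EtOAc, 40 °C). C3 equilibrates through the enol under the amine while the catalyst delivers hydride to one ketone face, and the cis preference selects the (3R) series. This should give cis-(3R,4R)-5,7-bis(triisopropylsilyloxy)-3-[2,2-dimethyl-5-(triisopropylsilyloxy)-2H-chromen-6-yl]chroman-4-ol F1. Oxidation of C4 with Dess–Martin periodinane and NaHCO3 in CH2Cl2, which does not enolise the ketone, returns 21.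

2. Step 10. The electron-rich α-chloro ether may ionise under TiCl4 and alkylate another ring A, or decompose during its preparation and handling, before the enolate captures it, so that C–C bond formation stalls. The fallback sets out from imide 11 and phenol 13 and comes back at 17. The Cl3Ti enolate of 11 is hydroxymethylated with s-trioxane and a second equivalent of TiCl4 (CH2Cl2, 0 °C) under the same facial control, giving (4S)-4-benzyl-3-{(2R)-2-[2,2-dimethyl-5-(triisopropylsilyloxy)-2H-chromen-6-yl]-3-hydroxypropanoyl}oxazolidin-2-one F2. Its primary alcohol is then etherified with 13 under Mitsunobu conditions (PPh3, DIAD, toluene, 0 °C). Allylic strain in the imide keeps the α-hydrogen out of alignment with the carbonyl, so elimination should be slow. This gives 17, and compounds 14 and 15 are no longer needed.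

3. Step 11. Hydroperoxide or hydroxide may attack the ring carbonyl of the hindered imide, base may cause β-elimination of the aryloxide or epimerisation at the α-aryl carbon, or an aryl silyl ether may be lost. The fallback sets out from 17 and comes back at 19. Reductive removal of the auxiliary (LiBH4, MeOH, Et2O, 0 °C) should give (2S)-3-[3,5-bis(triisopropylsilyloxy)phenoxy]-2-[2,2-dimethyl-5-(triisopropylsilyloxy)-2H-chromen-6-yl]propan-1-ol F3, in which the stereocentre is no longer next to a carbonyl. Direct oxidation of the primary alcohol with TEMPO (cat.) and PhI(OAc)2 in MeCN/H2O then gives acid 19.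

**Further compounds**

F1 | step 12 | (3R,4R)-5,7-bis(triisopropylsilyloxy)-3-[2,2-dimethyl-5-(triisopropylsilyloxy)-2H-chromen-6-yl]chroman-4-ol (cis) | CC1(C)C=Cc2c(ccc([C@@H]3COc4cc(O[Si](C(C)C)(C(C)C)C(C)C)cc(O[Si](C(C)C)(C(C)C)C(C)C)c4[C@@H]3O)c2O[Si](C(C)C)(C(C)C)C(C)C)O1
F2 | step 10 | (4S)-4-benzyl-3-{(2R)-2-[2,2-dimethyl-5-(triisopropylsilyloxy)-2H-chromen-6-yl]-3-hydroxypropanoyl}oxazolidin-2-one | CC1(C)C=Cc2c(ccc([C@@H](C(=O)N3[C@@H](Cc4ccccc4)COC3=O)CO)c2O[Si](C(C)C)(C(C)C)C(C)C)O1
F3 | step 11 | (2S)-3-[3,5-bis(triisopropylsilyloxy)phenoxy]-2-[2,2-dimethyl-5-(triisopropylsilyloxy)-2H-chromen-6-yl]propan-1-ol | CC1(C)C=Cc2c(ccc([C@@H](CO)COc3cc(O[Si](C(C)C)(C(C)C)C(C)C)cc(O[Si](C(C)C)(C(C)C)C(C)C)c3)c2O[Si](C(C)C)(C(C)C)C(C)C)O1
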